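**Plan**

1. Chromane numbering is used for the bicyclic core (O1, C2, C3, C4, C4a, C5, C6, C7, C8, C8a). Ring A is cut at C6–C7 and C8–C8a, which separates a two-carbon acyl unit C7–C8 (carrying the 3-phenylpropanoate arm) from a 5-acyl-6-(methylthio)dihydropyran. The ketone bond C4a–C5 is cut next, and the prenyl CH= and the isobutenyl CH= are joined in thought into one cyclohexene C=C.
2. Forward: ring B by hetero-Diels–Alder reaction; a cyclohexene acid from (S)-cyclohex-3-enecarboxylic acid; union by vinyllithium/Weinreb ketone synthesis; ring A by a one-pot acylation/addition–elimination; then the temporary cyclohexene (C1′ = C6, C3′=C4′, chain on C5′) is opened to the two side chains.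
3. Enabling feature: C7 is a ketone between quaternary C6 and C8, and C8=C8a is the enol-ether bond of the vinylogous ester O1–C8a=C8–C7=O. C7–C8 is therefore a ketene-like unit (electrophilic C7, nucleophilic C8), C6 is an enolate carbon of the C5 ketone, and C8a is a vinylogous acyl carbon that can carry a leaving group.
4. Stereochemistry: C2/C3 (cis) from a catalytic asymmetric endo hetero-Diels–Alder reaction; the benzylic centre from catalytic desymmetrisation of 3-phenylglutaric anhydride; the side-chain CH by anti-SN2′ relay from the purchased (S)-acid; C6 by equatorial acylation of the exocyclic enolate on the temporary cyclohexene, relayed from that CH.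
5. Temporary elements: the spiro-cyclohexene (removes the enolate-geometry problem at C6; later cleaved to prenyl + 2-methylprop-1-enyl), the C4 silyl ether (keeps C3–H non-acidic in the base steps), the dioxolane (masked isopropenyl group).

Key step: step 13

Assumption: diene 2 is treated as a purchasable 1-methoxy-3-silyloxy diene; CIP labels refer to the tautomers drawn, and centres that are destroyed later (C6 of 3, the diol carbons of 28, C1′ of F3, C8 of F4) are left open in the SMILES.

**Route**

Step 1
Reactants: 1 acetaldehyde; 2 (1E,3Z)-1-methoxy-3-(trimethylsilyloxy)penta-1,3-diene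
Product: 4 (2R,3S)-2,3-dimethyl-2,3-dihydro-4H-pyran-4-one (cis), via silyl enol ether cycloadduct 3 (not isolated)
Conditions: Cr(III) tridentate Schiff-base catalyst (aminoindanol type, 3 mol %, the enantiomer that gives 2R,3S), 4 Å MS, TBME, 0 °C; then TFA, CH2Cl2, 0 °C
Reagents that add atoms: none
Why: Catalytic asymmetric hetero-Diels–Alder reaction of a 1-methoxy-3-silyloxy diene with an aldehyde, in which the endo transition state places the aldehyde methyl cis to the (Z)-methyl of the diene, the chiral Lewis acid fixes the absolute sense, and acid then cleaves the silyl enol ether and expels methanol to give the enone.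

Step 2
Reactants: 4 (2R,3S)-2,3-dimethyl-2,3-dihydro-4H-pyran-4-one
Product: 5 (2R,3R,4R)-2,3-dimethyl-3,4-dihydro-2H-pyran-4-ol (all-cis)
Conditions: NaBH4, CeCl3·7H2O, MeOH, −78 °C
Reagents that add atoms: none
Why: Luche 1,2-reduction in which hydride should enter anti to the pseudo-axial C3 methyl group, giving the all-cis alcohol; this carbinol centre is temporary (re-oxidised in step 15) and serves to remove the acidity of C3–H during the later base steps.

Step 3
Reactants: 5 (2R,3R,4R)-2,3-dimethyl-3,4-dihydro-2H-pyran-4-ol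
Product: 6 all-cis 4-(tert-butyldimethylsilyloxy)-2,3-dimethyl-3,4-dihydro-2H-pyran
Conditions: TBSCl, imidazole, DMF, rt
Reagents that add atoms: tert-butyldimethylsilyl chloride, CC(C)(C)[Si](C)(C)Cl
Why: Standard silyl ether formation on a secondary allylic alcohol; no stereocentre is touched.

Step 4
Reactants: 6 all-cis 4-(tert-butyldimethylsilyloxy)-2,3-dimethyl-3,4-dihydro-2H-pyran
Product: 8 all-cis 4-(tert-butyldimethylsilyloxy)-2,3-dimethyl-6-(methylsulfanyl)-3,4-dihydro-2H-pyran, via 6-lithio enol ether 7 (not isolated)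
Conditions: t-BuLi, THF, −78 → 0 °C; MeSSMe, −78 °C
Reagents that add atoms: dimethyl disulfide, CSSC
Why: Vinylic α-lithiation of a cyclic enol ether (the C1-lithiation known for silyl-protected glycals) followed by sulfenylation gives the ketene O,S-acetal and so installs the leaving group on pyran C6 (C8a of the target).

Step 5
Reactants: 8 all-cis 4-(tert-butyldimethylsilyloxy)-2,3-dimethyl-6-(methylsulfanyl)-3,4-dihydro-2H-pyran
Product: 9 all-cis 4-(tert-butyldimethylsilyloxy)-5-iodo-2,3-dimethyl-6-(methylsulfanyl)-3,4-dihydro-2H-pyran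
Conditions: NIS, NaHCO3, MeCN, 0 °C
Reagents that add atoms: N-iodosuccinimide, O=C1CCC(=O)N1I
Why: Electrophilic iodination of the electron-rich ketene O,S-acetal at its β-carbon (pyran C5, the future C4a), the thionium/oxocarbenium ion losing H-5, as in the halogenation of ketene acetals and glycals.

Step 6
Reactants: 10 (S)-cyclohex-3-ene-1-carboxylic acid
Product: 11 (1S,4S,5S)-4-iodo-6-oxabicyclo[3.2.1]octan-7-one
Conditions: I2, KI, NaHCO3, H2O/CH2Cl2, 0 °C → rt
Reagents that add atoms: iodine, II
Why: Iodolactonisation, in which the carboxylate opens the iodonium ion trans to iodine to give the bridged γ-lactone, so the purchased stereocentre fixes both new centres.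

Step 7
Reactants: 11 (1S,4S,5S)-4-iodo-6-oxabicyclo[3.2.1]octan-7-one
Product: 12 (1S,5S)-6-oxabicyclo[3.2.1]oct-3-en-7-one
Conditions: DBU, toluene, 80 °C
Reagents that add atoms: none
Why: E2 dehydroiodination through the anti-periplanar H-3/I-4 pair gives the allylic (vinyl) lactone.

Step 8
Reactants: 12 (1S,5S)-6-oxabicyclo[3.2.1]oct-3-en-7-one; 13 2-(2-bromoethyl)-2-methyl-1,3-dioxolane
Product: 15 (1R,5S)-5-[2-(2-methyl-1,3-dioxolan-2-yl)ethyl]cyclohex-3-ene-1-carboxylic acid (trans), via Grignard reagent 14 (not isolated)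
Conditions: Mg, THF (13 → 14); CuBr·SMe2 (10 mol %), THF, −30 °C, add 12; then 1 M HCl
Reagents that add atoms: none
Why: Copper-catalysed anti-SN2′ allylic substitution of a vinyl lactone by a Grignard reagent, in which the alkyl group enters at the γ-carbon on the face opposite the lactone C–O bond, so the new stereocentre (the later side-chain CH) is set trans to the carboxyl group by relay from the purchased centre.

Step 9
Reactants: 15 (1R,5S)-5-[2-(2-methyl-1,3-dioxolan-2-yl)ethyl]cyclohex-3-ene-1-carboxylic acid
Product: 16 N-methoxy-N-methyl amide of 15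
Conditions: MeNH(OMe)·HCl, EDC·HCl, i-Pr2NEt, DMAP (cat.), CH2Cl2, rt
Reagents that add atoms: N,O-dimethylhydroxylamine hydrochloride, CNOC.Cl
Why: Carbodiimide amide coupling to the Weinreb amide under conditions that leave the dioxolane intact.

Step 10
Reactants: 9 all-cis 4-(tert-butyldimethylsilyloxy)-5-iodo-2,3-dimethyl-6-(methylsulfanyl)-3,4-dihydro-2H-pyran; 16 Weinreb amide
Product: 18 [all-cis 4-(tert-butyldimethylsilyloxy)-2,3-dimethyl-6-(methylsulfanyl)-3,4-dihydro-2H-pyran-5-yl] {trans-5-[2-(2-methyl-1,3-dioxolan-2-yl)ethyl]cyclohex-3-en-1-yl} ketone, via 5-lithio ketene acetal 17 (not isolated)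
Conditions: t-BuLi (2 equiv), Et2O, −78 °C; add 16, −78 → −20 °C; H2O
Reagents that add atoms: none
Why: Iodine–lithium exchange and Weinreb ketone synthesis, the chelated tetrahedral adduct preventing over-addition; the configuration of the ketone α-carbon is of no consequence because it is enolised in step 13.

Step 11
Reactants: 19 3-phenylglutaric anhydride
Product: 20 (3S)-5-methoxy-5-oxo-3-phenylpentanoic acid
Conditions: MeOH, (DHQD)2AQN or (DHQ)2AQN (cat.; the pseudo-enantiomer that gives the S acid), Et2O, −30 °C
Reagents that add atoms: methanol, CO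
Why: Catalytic enantioselective alcoholysis (desymmetrisation) of a prochiral cyclic anhydride by a modified cinchona alkaloid, which differentiates the enantiotopic carbonyl groups and so sets the benzylic stereocentre.

Step 12
Reactants: 20 (3S)-5-methoxy-5-oxo-3-phenylpentanoic acid
Product: 21 methyl (3S)-5-(1H-benzotriazol-1-yl)-5-oxo-3-phenylpentanoate
Conditions: 1H-benzotriazole, SOCl2, CH2Cl2, rt
Reagents that add atoms: 1H-benzotriazole, c1ccc2[nH]nnc2c1
Why: Conversion of the acid into its N-acylbenzotriazole, a neutral acyl donor of the kind known to acylate ketone enolates at carbon; the stereocentre is not involved.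

Step 13
Reactants: 18 pyranyl cyclohexenyl ketone; 21 methyl (3S)-5-(1H-benzotriazol-1-yl)-5-oxo-3-phenylpentanoate
Product: 24 methyl (3S)-3-{spiro[chromene-6,1′-cyclohex-3′-ene] core: 4-(tert-butyldimethylsilyloxy)-5-hydroxy-2,3-dimethyl-7-oxo-5′-[2-(2-methyl-1,3-dioxolan-2-yl)ethyl], attached through C8}-3-phenylpropanoate (C7 carbonyl cis to the 5′ chain), via lithium enolate 22 (not isolated), via C6-acyl diketone 23 (not isolated)
Conditions: LiHMDS (1.05 equiv), THF, −78 °C; MgBr2·OEt2; 21, −78 → −20 °C; LiHMDS (2.2 equiv), −20 → 0 °C; then cold 0.5 M HCl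
Reagents that add atoms: none
Why: Deprotonation of 18 can only occur at the cyclohexenyl methine (the future C6, α to the C5 ketone; C3–H is not acidic while C4 is sp3), and the exocyclic enolate 22 is acylated at carbon by 21 to give the 2,2-disubstituted 1,3-diketone 23 (C6–C7 bond); the second portion of base enolises the new C7 ketone towards C8, and this enolate adds to C8a of the β-alkoxy-β-methylthio enone and expels methanethiolate (addition–elimination, C8–C8a bond), after which the acidic ring-A enol is deprotonated so that the sequence ends in a thermodynamic sink. The closest known reaction types are the Claisen-type C-acylation of ketone enolates by N-acylbenzotriazoles and the enolate annulations of α-oxoketene S,S- and O,S-acetals; taken together the acyl donor serves as a ketene-like C7–C8 unit in an anionic formal [4+2] annulation. Ring A closes by 6-endo-trig attack of C8 on C8a (the C4a=C8a bond lies inside the new ring), followed by loss of the thiolate and enolisation, which leaves the C8=C8a double bond of the product. The only new stereocentre is C6: because both of its alkyl arms are CH2 groups of the temporary cyclohexene, the E/Z geometry of the enolate has no stereochemical consequence, and the acyl donor should approach equatorially, as is usual for exocyclic cyclohexyl enolates, on the face cis to the pseudo-equatorial C5′ chain, which places C7 cis to that chain as the target requires after ring opening. The step needs C- over O-acylation (magnesium counter-ion and the soft N-acyl azole), enolisation of the C7 ketone in preference to the methyl ester (more acidic, and only its enolate can close a six-membered ring), and an inert ring B (secured by the C4 silyl ether, which removes the C3–H acidity and the β-elimination path of a 4-pyranone).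

Step 14
Reactants: 24 spiro vinylogous acid (C4 silyl ether)
Product: 25 C4 alcohol of 24
Conditions: TBAF, AcOH, THF, 0 °C
Reagents that add atoms: none
Why: Fluoride cleavage of the secondary silyl ether under acetic acid buffering; the alcohol is taken on directly because it is a β-hydroxy vinylogous acid.

Step 15
Reactants: 25 C4 alcohol
Product: 26 spiro β-triketone (4-hydroxy-5,7-dioxo core of the target, enolised at C4), dioxolane intact
Conditions: Dess–Martin periodinane, pyridine, CH2Cl2, 0 °C
Reagents that add atoms: none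
Why: Dess–Martin oxidation of the allylic C4 alcohol gives the ketone, which enolises towards C4a into the chelated β-triketone, so the cis C2/C3 pair is not exposed to enolising conditions.

Step 16
Reactants: 26 spiro β-triketone (dioxolane)
Product: 27 spiro β-triketone with a 3-oxobutyl chain on C5′
Conditions: PPTS, THF/H2O, 45 °C
Reagents that add atoms: water, O
Why: Acid-catalysed hydrolysis of the dioxolane to the methyl ketone at a stage where no acid-sensitive trisubstituted alkene is yet present.

Step 17
Reactants: 27 spiro β-triketone methyl ketone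
Product: 29 dialdehyde [C6 carries CH2CHO; the side-chain CH carries CHO and the 3-oxobutyl group], via cis-diol 28 (not isolated)
Conditions: OsO4 (2 mol %), NaIO4, 2,6-lutidine, dioxane/H2O, rt
Reagents that add atoms: sodium periodate, [Na+].[O-]I(=O)(=O)=O (oxygen source, relayed by catalytic osmium tetroxide, O=[Os](=O)(=O)=O)
Why: Lemieux–Johnson cleavage, in which osmylation should take place at the only isolated alkene (the enol and enol-ether double bonds are conjugated to carbonyl groups) and periodate cleaves the diol, opening the temporary ring without touching C6 or the side-chain CH.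

Step 18
Reactants: 29 dialdehyde
Product: 30 methyl (3S)-3-[4-hydroxy-2,3-dimethyl-6-(3-methylbut-2-enyl)-6-[2-(2-methylprop-1-enyl)-5-oxohexyl]-5,7-dioxo-chromen-8-yl]-3-phenylpropanoate
Conditions: i-PrPPh3I, n-BuLi, THF, 0 °C; add 29, −78 → 0 °C
Reagents that add atoms: isopropyltriphenylphosphonium iodide, CC(C)[P+](c1ccccc1)(c1ccccc1)c1ccccc1.[I-]
Why: Double Wittig olefination with the non-stabilised isopropylidene ylide turns both aldehydes into 2-methylprop-1-enyl groups (the prenyl group on C6 and the isobutenyl group on the side-chain stereocentre), the triketone being protected as its enolate and the methyl ketone reacting much more slowly.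

Step 19
Reactants: 30 bis(2-methylprop-1-enyl) methyl ketone
Product: 31 methyl ester of the target
Conditions: MePPh3Br, KOt-Bu, THF, 0 °C → rt
Reagents that add atoms: methyltriphenylphosphonium bromide, C[P+](c1ccccc1)(c1ccccc1)c1ccccc1.[Br-]
Why: Wittig methylenation of the methyl ketone gives the 1,1-disubstituted alkene; the ester and the enolised triketone do not react with the ylide.

Step 20
Reactants: 31 methyl ester of the target
Product: 32 (3S)-3-[(2R,3S,6S)-4-hydroxy-2,3-dimethyl-6-(3-methylbut-2-en-1-yl)-6-[(2S)-5-methyl-2-(2-methylprop-1-en-1-yl)hex-5-en-1-yl]-5,7-dioxo-3,5,6,7-tetrahydro-2H-chromen-8-yl]-3-phenylpropanoic acid (CNP0155375.1)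
Conditions: LiOH, THF/H2O, 0 °C → rt; then 1 M HCl
Reagents that add atoms: lithium hydroxide, [Li+].[OH-]
Why: Saponification of the methyl ester; the β-triketone is present as its delocalised anion, which keeps C3–H non-acidic and disfavours retro-Michael loss of the side chain.

**Compound list**

1 | acetaldehyde | CC=O | starting material
2 | (1E,3Z)-1-methoxy-3-(trimethylsilyloxy)penta-1,3-diene | CO/C=C/C(O[Si](C)(C)C)=C/C | starting material
3 | cis-2,3-dimethyl-6-methoxy-4-(trimethylsilyloxy)-3,6-dihydro-2H-pyran (cycloadduct) | COC1C=C(O[Si](C)(C)C)[C@@H](C)[C@@H](C)O1 | intermediate (not isolated)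
4 | (2R,3S)-2,3-dimethyl-2,3-dihydro-4H-pyran-4-one | O=C1C=CO[C@H](C)[C@@H]1C | intermediate
5 | (2R,3R,4R)-2,3-dimethyl-3,4-dihydro-2H-pyran-4-ol (all-cis) | O[C@@H]1C=CO[C@H](C)[C@@H]1C | intermediate
6 | all-cis 4-(tert-butyldimethylsilyloxy)-2,3-dimethyl-3,4-dihydro-2H-pyran | CC(C)(C)[Si](C)(C)O[C@@H]1C=CO[C@H](C)[C@@H]1C | intermediate
7 | 6-lithio derivative of 6 | CC(C)(C)[Si](C)(C)O[C@@H]1C=C([Li])O[C@H](C)[C@@H]1C | intermediate (not isolated)
8 | all-cis 4-(tert-butyldimethylsilyloxy)-2,3-dimethyl-6-(methylsulfanyl)-3,4-dihydro-2H-pyran | CC(C)(C)[Si](C)(C)O[C@@H]1C=C(SC)O[C@H](C)[C@@H]1C | intermediate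
9 | all-cis 4-(tert-butyldimethylsilyloxy)-5-iodo-2,3-dimethyl-6-(methylsulfanyl)-3,4-dihydro-2H-pyran | CC(C)(C)[Si](C)(C)O[C@@H]1C(I)=C(SC)O[C@H](C)[C@@H]1C | intermediate
10 | (S)-cyclohex-3-ene-1-carboxylic acid | OC(=O)[C@@H]1CC=CCC1 | starting material
11 | (1S,4S,5S)-4-iodo-6-oxabicyclo[3.2.1]octan-7-one | O=C1O[C@H]2C[C@@H]1CC[C@@H]2I | intermediate
12 | (1S,5S)-6-oxabicyclo[3.2.1]oct-3-en-7-one | O=C1O[C@H]2C[C@@H]1CC=C2 | intermediate
13 | 2-(2-bromoethyl)-2-methyl-1,3-dioxolane | CC1(CCBr)OCCO1 | starting material
14 | [2-(2-methyl-1,3-dioxolan-2-yl)ethyl]magnesium bromide | CC1(CC[Mg]Br)OCCO1 | intermediate (not isolated)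
15 | (1R,5S)-5-[2-(2-methyl-1,3-dioxolan-2-yl)ethyl]cyclohex-3-ene-1-carboxylic acid (trans) | OC(=O)[C@@H]1CC=C[C@@H](CCC2(C)OCCO2)C1 | intermediate
16 | N-methoxy-N-methyl amide of 15 | CON(C)C(=O)[C@@H]1CC=C[C@@H](CCC2(C)OCCO2)C1 | intermediate
17 | 5-lithio derivative formed from 9 | CC(C)(C)[Si](C)(C)O[C@@H]1C([Li])=C(SC)O[C@H](C)[C@@H]1C | intermediate (not isolated)
18 | pyran-5-yl cyclohex-3-enyl ketone (4-silyloxy, 6-methylsulfanyl; trans-5′-dioxolanylethyl) | CC(C)(C)[Si](C)(C)O[C@@H]1C(C(=O)[C@@H]2CC=C[C@@H](CCC3(C)OCCO3)C2)=C(SC)O[C@H](C)[C@@H]1C | intermediate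
19 | 3-phenylglutaric anhydride | O=C1CC(c2ccccc2)CC(=O)O1 | starting material
20 | (3S)-5-methoxy-5-oxo-3-phenylpentanoic acid | OC(=O)C[C@@H](CC(=O)OC)c1ccccc1 | intermediate
21 | methyl (3S)-5-(1H-benzotriazol-1-yl)-5-oxo-3-phenylpentanoate | O=C(C[C@@H](CC(=O)OC)c1ccccc1)n1nnc2ccccc12 | intermediate
22 | lithium enolate of 18 (exocyclic to the cyclohexene) | CC(C)(C)[Si](C)(C)O[C@@H]1C(C(O[Li])=C2CC=C[C@@H](CCC3(C)OCCO3)C2)=C(SC)O[C@H](C)[C@@H]1C | intermediate (not isolated)
23 | C6-acylated 1,3-diketone | CC(C)(C)[Si](C)(C)O[C@@H]1C(C(=O)[C@]2(C(=O)C[C@@H](CC(=O)OC)c3ccccc3)CC=C[C@@H](CCC4(C)OCCO4)C2)=C(SC)O[C@H](C)[C@@H]1C | intermediate (not isolated)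
24 | spiro[chromene-6,1′-cyclohexene] vinylogous acid, C4 silyl ether, dioxolane, methyl ester | CC1(CC[C@@H]2C=CC[C@]3(C2)C(O)=C4[C@@H](O[Si](C)(C)C(C)(C)C)[C@@H](C)[C@@H](C)OC4=C([C@@H](CC(=O)OC)c4ccccc4)C3=O)OCCO1 | intermediate
25 | C4 alcohol of 24 | CC1(CC[C@@H]2C=CC[C@]3(C2)C(O)=C4[C@@H](O)[C@@H](C)[C@@H](C)OC4=C([C@@H](CC(=O)OC)c4ccccc4)C3=O)OCCO1 | intermediate
26 | spiro β-triketone (4-hydroxy-5,7-dioxo), dioxolane | CC1(CC[C@@H]2C=CC[C@]3(C2)C(=O)C4=C(O)[C@@H](C)[C@@H](C)OC4=C([C@@H](CC(=O)OC)c4ccccc4)C3=O)OCCO1 | intermediate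
27 | spiro β-triketone with 3-oxobutyl chain | CC(=O)CC[C@@H]1C=CC[C@]2(C1)C(=O)C3=C(O)[C@@H](C)[C@@H](C)OC3=C([C@@H](CC(=O)OC)c3ccccc3)C2=O | intermediate
28 | cis-3′,4′-diol of 27 | CC(=O)CC[C@@H]1C(O)C(O)C[C@]2(C1)C(=O)C3=C(O)[C@@H](C)[C@@H](C)OC3=C([C@@H](CC(=O)OC)c3ccccc3)C2=O | intermediate (not isolated)
29 | dialdehyde (ring-opened) | CC(=O)CC[C@H](C=O)C[C@@]1(CC=O)C(=O)C2=C(O)[C@@H](C)[C@@H](C)OC2=C([C@@H](CC(=O)OC)c2ccccc2)C1=O | intermediate
30 | bis(2-methylprop-1-enyl) methyl ketone | CC(=O)CC[C@H](C=C(C)C)C[C@@]1(CC=C(C)C)C(=O)C2=C(O)[C@@H](C)[C@@H](C)OC2=C([C@@H](CC(=O)OC)c2ccccc2)C1=O | intermediate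
31 | methyl ester of the target | C=C(C)CC[C@H](C=C(C)C)C[C@@]1(CC=C(C)C)C(=O)C2=C(O)[C@@H](C)[C@@H](C)OC2=C([C@@H](CC(=O)OC)c2ccccc2)C1=O | intermediate
32 | CNP0155375.1 | C=C(C)CC[C@H](C=C(C)C)C[C@@]1(CC=C(C)C)C(=O)C2=C(O)[C@@H](C)[C@@H](C)OC2=C([C@@H](CC(=O)O)c2ccccc2)C1=O | target

**Totals and risks**

Total step count: 20. Longest linear sequence: 14 steps (1–5, 10, 13–20).

Step 13 (key step). The hindered, fully substituted enolate 22 may be acylated on oxygen instead of on C6, which would stop the annulation at an enol ester. The fallback accepts O-acylation and reaches ring A by known steps (enolate O-acylation, intramolecular addition–elimination, alkoxide-mediated 2-pyranone → cyclohexane-1,3-dione isomerisation by lactone opening and Dieckmann condensation). It sets out from 18 and 20 and returns at 24. Acid 20 is converted with oxalyl chloride into the acid chloride methyl (3R)-5-chloro-5-oxo-3-phenylpentanoate F1 (same spatial arrangement; the label changes with CIP priority). The potassium enolate of 18 (KHMDS, THF/HMPA) is acylated by it on oxygen to the enol ester F2. LiHMDS then forms the ester enolate, which attacks C8a and expels methanethiolate to give, after proton shift, the fused 2-pyranone F3. NaOMe in MeOH/THF at 50 °C opens the lactone to the ring-opened methyl ester F4 (not isolated), whose C6 enolate closes onto the ester to give 24; C6 is again set by equatorial attack on the cyclohexene.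

Step 14. The free C4 alcohol 25 is a β-hydroxy vinylogous acid and may lose water (towards a 2-alkylidene-1,3-dione) before or during oxidation. The fallback masks the ring-A enol first; it sets out from 24 and returns at 27, passing by 25 and 26. Compound 24 is O-methylated with TMSCHN2 (MeOH/toluene) to the methyl enol ether F5 (drawn as the C5–OMe isomer; the C7–OMe isomer would serve equally). TBAF gives the allylic alcohol F6, which has no acidic enol, and Dess–Martin oxidation gives the C4 ketone F7. Aqueous HCl in THF then hydrolyses both the β-methoxy enone and the dioxolane in one operation to give 27.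

Step 18. The strongly basic ylide may enolise the α-branched aldehyde of 29 (loss of configuration at the side-chain CH) or trigger aldol closure of the 1,6-dialdehyde. The fallback replaces the ylide by a sulfone-based olefination under Barbier conditions: Julia–Kocienski reaction of 29 with 1-phenyl-5-(propan-2-ylsulfonyl)-1H-tetrazole, LiHMDS being added last at −78 °C so that the sulfonyl anion is trapped by the aldehydes as it forms. It sets out from 29 and returns at 30; no new isolable compound arises (F0).

Further compounds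
F1 | step 13 | methyl (3R)-5-chloro-5-oxo-3-phenylpentanoate | O=C(Cl)C[C@@H](CC(=O)OC)c1ccccc1
F2 | step 13 | enol ester (O-acyl derivative of the enolate of 18) | CC(C)(C)[Si](C)(C)O[C@@H]1C(C(OC(=O)C[C@@H](CC(=O)OC)c2ccccc2)=C2CC=C[C@@H](CCC3(C)OCCO3)C2)=C(SC)O[C@H](C)[C@@H]1C
F3 | step 13 | fused 2-pyranone | O=C1OC(C2CC=C[C@@H](CCC3(C)OCCO3)C2)=C2[C@@H](O[Si](C)(C)C(C)(C)C)[C@@H](C)[C@@H](C)OC2=C1[C@@H](CC(=O)OC)c1ccccc1
F4 | step 13 | ring-opened methyl ester | COC(=O)C([C@@H](CC(=O)OC)c1ccccc1)C1=C(C(=O)C2CC=C[C@@H](CCC3(C)OCCO3)C2)[C@@H](O[Si](C)(C)C(C)(C)C)[C@@H](C)[C@@H](C)O1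
F5 | step 14 | methyl enol ether of 24 (C5–OMe) | CC1(CC[C@@H]2C=CC[C@]3(C2)C(OC)=C4[C@@H](O[Si](C)(C)C(C)(C)C)[C@@H](C)[C@@H](C)OC4=C([C@@H](CC(=O)OC)c4ccccc4)C3=O)OCCO1
F6 | step 14 | C4 alcohol of F5 | CC1(CC[C@@H]2C=CC[C@]3(C2)C(OC)=C4[C@@H](O)[C@@H](C)[C@@H](C)OC4=C([C@@H](CC(=O)OC)c4ccccc4)C3=O)OCCO1
F7 | step 14 | C4 ketone of F6 | CC1(CC[C@@H]2C=CC[C@]3(C2)C(OC)=C4C(=O)[C@@H](C)[C@@H](C)OC4=C([C@@H](CC(=O)OC)c4ccccc4)C3=O)OCCO1
F0 | step 18 | none | none
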